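Diplotrin A is disconnected at the bond between C2 of the γ-pyranone ring and C1' of the hydroquinone B ring. C2 is the β-carbon of a vinylogous ester and the B-ring carbon enters as an aryl bromide, so the union needs polarity reversal at C2. The key step exploits the C2–H of 3,7,8-trimethoxychromone, the only C–H of the pyranone ring, flanked by O1 and the C3 methoxy group: a TMP-zinc base metalates it, and Negishi coupling with commercial 1-bromo-2,4,5-trimethoxybenzene should give the complete flavone skeleton in one operation. The para-related 2',5'-oxygens of ring B then allow oxidative demethylation to the p-quinone and reduction to the hydroquinone.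

Key step: step 4

Remark: the target has no stereocentre and is achiral, so no stereocontrol is needed; epoxide 4 is a racemic, cis-fused transient intermediate.

Step 1
Reactants: 1 2'-hydroxy-3',4'-dimethoxyacetophenone
Product: 3 7,8-dimethoxy-4H-chromen-4-one, via enaminone 2 (not isolated)
Conditions: DMF-DMA (neat), 95 °C; then conc. HCl, CH2Cl2, 40 °C
Reagents that add atoms: N,N-dimethylformamide dimethyl acetal, COC(OC)N(C)C
Why: Condensation of the methyl ketone with DMF-DMA should give the enaminone, and acid then drives intramolecular oxa-Michael addition of the phenol with loss of dimethylamine, the standard enaminone route to 2,3-unsubstituted chromones.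

Step 2
Reactants: 3 7,8-dimethoxy-4H-chromen-4-one
Product: 5 3-hydroxy-7,8-dimethoxy-4H-chromen-4-one, via epoxychromanone 4 (not isolated)
Conditions: DMDO (fresh, from Oxone/acetone), acetone/CH2Cl2, 0 °C to rt; then p-TsOH (cat.), CH2Cl2, rt
Reagents that add atoms: dimethyldioxirane, CC1(C)OO1
Why: Dimethyldioxirane should epoxidise the C2=C3 bond under neutral conditions, and acid then opens the epoxide at C2 (oxocarbenium stabilised by O1) with loss of the C3 proton, an epoxidation/rearrangement sequence known to give 3-hydroxychromones.

Step 3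
Reactants: 5 3-hydroxy-7,8-dimethoxy-4H-chromen-4-one
Product: 6 3,7,8-trimethoxy-4H-chromen-4-one
Conditions: MeI, K2CO3, acetone, 56 °C
Reagents that add atoms: iodomethane, CI
Why: Williamson O-methylation of the acidic enolic 3-OH should proceed under mild carbonate conditions that do not open the pyranone ring.

Step 4
Reactants: 6 3,7,8-trimethoxy-4H-chromen-4-one; 7 1-bromo-2,4,5-trimethoxybenzene
Product: 9 3,7,8-trimethoxy-2-(2,4,5-trimethoxyphenyl)-4H-chromen-4-one, via dichromonylzinc 8 (not isolated)
Conditions: TMP2Zn·2MgCl2·2LiCl (0.6 equiv), THF, −30 °C to 25 °C; then 7, Pd(OAc)2 (cat.), SPhos (cat.), THF, 55 °C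
Reagents that add atoms: none
Why: The TMP-zinc amide, with MgCl2 bound to the C4 carbonyl, should remove the C2–H of 6 (an sp2 C–H alpha to O1 and next to the coordinating C3–OMe) to give the di(chromon-2-yl)zinc 8, so that the natively electrophilic C2 becomes the nucleophile. Pd(0)/SPhos then inserts into the C–Br bond of 7, the heteroaryl groups of 8 transmetalate in turn, and reductive elimination forms the C2–C1' bond (Negishi cross-coupling). The closest known reaction type is the zincation of chromones with TMP-zinc bases followed by Negishi arylation to flavones. No ring is closed and no stereocentre is formed. The step needs site selectivity for C2–H over C5–H and C6–H of the benzo ring, which the blocked C3 position, the higher acidity of C2–H and the mild, non-nucleophilic zinc amide should secure; SPhos is chosen because 7 is an electron-rich bromide and both partners carry an ortho methoxy group.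

Step 5
Reactants: 9 3,7,8-trimethoxy-2-(2,4,5-trimethoxyphenyl)-4H-chromen-4-one
Product: 11 diplotrin A, via quinone 10 (not isolated)
Conditions: CAN (2.5 equiv), MeCN/H2O, 0 °C; EtOAc extraction; then aq. Na2S2O4, EtOAc/H2O, rt, under Ar
Reagents that add atoms: water, O
Why: Cerium(IV) oxidative demethylation should convert the para-related 2',5'-dimethoxy pair of the electron-rich B ring into the p-quinone (oxygens from water) while the carbonyl-deactivated A ring and the 4'-OMe stay intact, and dithionite then reduces the quinone to the hydroquinone.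

Compound list
1 | 2'-hydroxy-3',4'-dimethoxyacetophenone, 1-(2-hydroxy-3,4-dimethoxyphenyl)ethan-1-one | CC(=O)c1ccc(OC)c(OC)c1O | starting material
2 | (E)-3-(dimethylamino)-1-(2-hydroxy-3,4-dimethoxyphenyl)prop-2-en-1-one (enaminone) | CN(C)/C=C/C(=O)c1ccc(OC)c(OC)c1O | intermediate
3 | 7,8-dimethoxy-4H-chromen-4-one | COc1ccc2c(c1OC)occc2=O | intermediate
4 | 2,3-epoxy-7,8-dimethoxychroman-4-one (racemic, cis-fused; one enantiomer drawn) | COc1ccc2c(c1OC)O[C@H]1O[C@H]1C2=O | intermediate
5 | 3-hydroxy-7,8-dimethoxy-4H-chromen-4-one | COc1ccc2c(c1OC)occ(O)c2=O | intermediate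
6 | 3,7,8-trimethoxy-4H-chromen-4-one | COc1ccc2c(c1OC)occ(OC)c2=O | intermediate
7 | 1-bromo-2,4,5-trimethoxybenzene | COc1cc(OC)c(Br)cc1OC | starting material
8 | bis(3,7,8-trimethoxy-4-oxo-4H-chromen-2-yl)zinc | COc1ccc2c(c1OC)oc([Zn]c1oc3c(OC)c(OC)ccc3c(=O)c1OC)c(OC)c2=O | intermediate
9 | 3,7,8-trimethoxy-2-(2,4,5-trimethoxyphenyl)-4H-chromen-4-one | COc1cc(OC)c(-c2oc3c(OC)c(OC)ccc3c(=O)c2OC)cc1OC | intermediate
10 | 2-methoxy-5-(3,7,8-trimethoxy-4-oxo-4H-chromen-2-yl)cyclohexa-2,5-diene-1,4-dione (quinone) | COC1=CC(=O)C(c2oc3c(OC)c(OC)ccc3c(=O)c2OC)=CC1=O | intermediate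
11 | diplotrin A, 2-(2,5-dihydroxy-4-methoxyphenyl)-3,7,8-trimethoxy-4H-chromen-4-one | COc1cc(O)c(-c2oc3c(OC)c(OC)ccc3c(=O)c2OC)cc1O | target

Total step count: 5
Longest linear sequence: 5 steps (1 to 11; 7 is used as purchased)

Steps most likely to fail

Step 4. The zincation may take place at C5–H or C6–H of the benzo ring, the zinc species may be protonated before coupling, or transmetalation may stall at the doubly ortho-substituted palladium centre. The fallback makes the same bond without metals and with the opposite polarity assignment, setting out from 5. The C3 enol of 5 makes C2 nucleophilic, as in kojic acid. Conjugate addition to commercial 2-methoxy-1,4-benzoquinone (Sc(OTf)3 cat., MeCN, rt) should occur at C5 of the quinone, beta to its more electrophilic carbonyl. Tautomerisation should then give 2-(2,5-dihydroxy-4-methoxyphenyl)-3-hydroxy-7,8-dimethoxy-4H-chromen-4-one F1. Exhaustive O-methylation of F1 (MeI, K2CO3, DMF, under Ar) comes back to the route at 9.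

Step 5. The oxidative demethylation may run across the 4',5'-pair to an ortho-quinone, may over-oxidise or nitrate the B ring, or the hydroquinone may re-oxidise on work-up. The fallback avoids any oxidation by carrying the two hydroquinone oxygens as benzyl ethers. Commercial 2-methoxyhydroquinone is benzylated (BnBr, K2CO3, DMF) to 1,4-bis(benzyloxy)-2-methoxybenzene F2. Bromination para to the methoxy group (NBS, MeCN, 0 °C) gives 1,4-bis(benzyloxy)-2-bromo-5-methoxybenzene F3. The fallback sets out from 6, which is zincated to 8 as in step 4 and coupled with F3 under the same Negishi conditions. This should give 2-[2,5-bis(benzyloxy)-4-methoxyphenyl]-3,7,8-trimethoxy-4H-chromen-4-one F4. Hydrogenolysis of F4 (H2, Pd/C, EtOAc) comes back to the route at 11.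

Step 2. Epoxidation of the electron-poor enone may be slow, and the epoxide may open to ring-cleaved products instead of rearranging. The fallback introduces the C3 oxygen by nitrosation and sets out from 3. Conjugate reduction (H2, Pd/C, EtOAc, stopped after one equivalent) should give 7,8-dimethoxychroman-4-one F5. Alpha-nitrosation (isoamyl nitrite, conc. HCl, EtOH) gives 3-(hydroxyimino)-7,8-dimethoxychroman-4-one F6. F6 is hydrolysed in the same acidic medium to the 3,4-dione, whose enol is 5, where the route is rejoined.

Further compounds
F1 | step 4 | 2-(2,5-dihydroxy-4-methoxyphenyl)-3-hydroxy-7,8-dimethoxy-4H-chromen-4-one | COc1cc(O)c(-c2oc3c(OC)c(OC)ccc3c(=O)c2O)cc1O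
F2 | step 5 | 1,4-bis(benzyloxy)-2-methoxybenzene | COc1cc(OCc2ccccc2)ccc1OCc1ccccc1
F3 | step 5 | 1,4-bis(benzyloxy)-2-bromo-5-methoxybenzene | COc1cc(OCc2ccccc2)c(Br)cc1OCc1ccccc1
F4 | step 5 | 2-[2,5-bis(benzyloxy)-4-methoxyphenyl]-3,7,8-trimethoxy-4H-chromen-4-one | COc1cc(OCc2ccccc2)c(-c2oc3c(OC)c(OC)ccc3c(=O)c2OC)cc1OCc1ccccc1
F5 | step 2 | 7,8-dimethoxychroman-4-one | COc1ccc2c(c1OC)OCCC2=O
F6 | step 2 | 3-(hydroxyimino)-7,8-dimethoxychroman-4-one | COc1ccc2c(c1OC)OCC(=NO)C2=O
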